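The plan cuts the cyclohexane ring at C1–C6 and C2–C3 (carotenoid numbering), so that C1 with its two methyl groups and C2 are simply isobutene, and C3–C6 is an open chain from (R)-citramalic acid that already holds the C5 carbinol. In one radical chain operation isobutene is stitched between the C3 iodide and the C6 acylgermane of 7 to give (R)-2-hydroxy-2,6,6-trimethylcyclohexanone. The step exploits the quaternary gem-dimethyl carbon C1, flanked in the ring by the C2 methylene and by the carbinol carbon C6, which can pass through the ketone level. Chelation-controlled alkynylation then sets C6, and a Wittig reaction and oxidation complete the polyene acid.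

Key step: step 5

Remark: atoms carry carotenoid numbers (ring C1–C6 with C5 and C6 the carbinol carbons, chain C7–C15 then C15'–C12'). (R)-Citramalic acid, (2E)-3-methylpent-2-en-4-yn-1-ol and (2E,4E,6E)-2,7-dimethylocta-2,4,6-trienedial are taken as commercially available.

Step 1
Reactants: 1 (R)-citramalic acid
Product: 2 2-[(4R)-2,2,4-trimethyl-5-oxo-1,3-dioxolan-4-yl]acetic acid
Conditions: 2,2-dimethoxypropane, PPTS (cat.), CH2Cl2, rt
Reagents that add atoms: 2,2-dimethoxypropane, COC(C)(C)OC
Why: Acid-catalysed acetal exchange should close the five-membered dioxolanone on the tertiary hydroxyl and its own carboxyl group (as with malic acid), which leaves the other carboxyl group free and does not touch C5.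

Step 2
Reactants: 2 2-[(4R)-2,2,4-trimethyl-5-oxo-1,3-dioxolan-4-yl]acetic acid
Product: 4 (3R)-3-hydroxy-3-methyloxolan-2-one, via hydroxyethyl dioxolanone 3 (not isolated)
Conditions: BH3·SMe2, THF, 0 °C to rt; H2O; then TsOH (cat.), CH2Cl2, rt
Reagents that add atoms: none
Why: Chemoselective borane reduction of the free carboxylic acid beside the dioxolanone ester, followed by acid-catalysed translactonization that expels acetone, should give the five-membered lactone with C5 unchanged.

Step 3
Reactants: 4 (3R)-3-hydroxy-3-methyloxolan-2-one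
Product: 6 (2R)-2,4-dihydroxy-2-methyl-1-(triphenylgermyl)butan-1-one, via dilithium lactolate 5 (not isolated)
Conditions: Ph3GeLi (2.2 equiv, from Ph3GeH and n-BuLi, THF, 0 °C), THF, −78 °C; aq. NH4Cl at −78 °C
Reagents that add atoms: triphenylgermyllithium (made in the flask from triphenylgermane and n-BuLi), [Li][Ge](c1ccccc1)(c1ccccc1)c1ccccc1
Why: Nucleophilic acyl substitution of an ester by a germyllithium reagent (the known ester route to acylgermanes) should stop after one addition, because the first equivalent deprotonates the hydroxyl group and the mono-adduct persists as lactolate 5 until the cold quench.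

Step 4
Reactants: 6 (2R)-2,4-dihydroxy-2-methyl-1-(triphenylgermyl)butan-1-one
Product: 7 (2R)-2-hydroxy-4-iodo-2-methyl-1-(triphenylgermyl)butan-1-one
Conditions: I2, PPh3, imidazole, CH2Cl2, 0 °C, dark
Reagents that add atoms: iodine, II
Why: Appel-type iodination should convert only the primary alcohol by SN2 displacement, since the tertiary hydroxyl next to the acyl group is too hindered to be activated.

Step 5
Reactants: 7 (2R)-2-hydroxy-4-iodo-2-methyl-1-(triphenylgermyl)butan-1-one; 8 isobutene
Product: 9 (2R)-2-hydroxy-2,6,6-trimethylcyclohexan-1-one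
Conditions: 8 (large excess, condensed), (Me3Sn)2 (10 mol %), PhH, hν (sunlamp), sealed tube, 30–40 °C
Reagents that add atoms: none
Why: Proposed new method: a triphenylgermyl radical abstracts iodine from 7, the primary C3 radical adds to the CH2 terminus of isobutene (C2–C3 bond), the resulting nucleophilic tertiary C1 radical attacks the acylgermane carbonyl carbon C6 (C1–C6 bond), and the alkoxy radical expels Ph3Ge•, which carries the chain. The closest known reaction type is the intramolecular radical cyclization of iodoalkyl acylgermanes to cycloalkanones, here preceded by an intermolecular addition to an unactivated alkene. The six-membered ring closes in the 6-exo-trig mode onto the C=O group. No stereocenter is created, since C1 carries two methyl groups and C6 becomes a carbonyl carbon, and C5 (R, from citramalic acid) is not involved. The step needs addition of the C3 radical to isobutene before the chain dies, attack at CH2 and not at the substituted carbon, and ring closure before a second isobutene adds. These are secured by the absence of any hydrogen-atom donor together with the large excess of alkene, by the stability of the tertiary radical, and by the fast attack of alkyl radicals on acylgermanes combined with the poor radical homopropagation of isobutene.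

Step 6
Reactants: 9 (2R)-2-hydroxy-2,6,6-trimethylcyclohexan-1-one; 10 (2E)-3-methylpent-2-en-4-yn-1-ol
Product: 12 (1S,2R)-1-[(3E)-5-hydroxy-3-methylpent-3-en-1-yn-1-yl]-2,6,6-trimethylcyclohexane-1,2-diol, via bromomagnesium acetylide 11 (not isolated)
Conditions: 10 (3 equiv), EtMgBr (6 equiv), THF, 0 °C to rt; then 9, THF, 0 to 50 °C; aq. NH4Cl
Reagents that add atoms: none
Why: Chelation-controlled Grignard addition to the non-enolizable ketone is expected to run through the five-membered magnesium chelate of the C5 alkoxide and the C6 carbonyl, in which the C5 methyl is axial, so that the slim alkynyl group enters axially anti to the axial methyl groups and C7 ends up cis to the C5 oxygen (trans-diol, C6 set by C5).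

Step 7
Reactants: 12 (1S,2R)-1-[(3E)-5-hydroxy-3-methylpent-3-en-1-yn-1-yl]-2,6,6-trimethylcyclohexane-1,2-diol
Product: 13 (1R,2R)-1-[(1E,3E)-5-hydroxy-3-methylpenta-1,3-dien-1-yl]-2,6,6-trimethylcyclohexane-1,2-diol
Conditions: LiAlH4, THF, reflux; then H2O, aq. NaOH
Reagents that add atoms: none
Why: Hydroxyl-directed trans-hydroalumination of the propargylic alkoxide (LiAlH4 reduction of a propargylic alcohol) and protonolysis should give the (E)-C7=C8 alkene without touching the C9=C10 alkene or the carbinol centers (the C6 descriptor changes from S to R only through the CIP priorities).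

Step 8
Reactants: 13 (1R,2R)-1-[(1E,3E)-5-hydroxy-3-methylpenta-1,3-dien-1-yl]-2,6,6-trimethylcyclohexane-1,2-diol
Product: 15 [(2E,4E)-5-[(1R,2R)-1,2-dihydroxy-2,6,6-trimethylcyclohexyl]-3-methylpenta-2,4-dien-1-yl]triphenylphosphonium bromide, via allylic bromide 14 (not isolated)
Conditions: CBr4 (1.1 equiv), PPh3 (2.5 equiv), CH2Cl2, 0 °C to rt
Reagents that add atoms: triphenylphosphine, c1ccc(cc1)P(c1ccccc1)c1ccccc1; carbon tetrabromide, BrC(Br)(Br)Br
Why: Appel bromination of the primary allylic alcohol followed by SN2 quaternization of the dienyl bromide by the excess phosphine should give the phosphonium salt under non-acidic conditions, which spares the ionizable tertiary allylic C6 hydroxyl group.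

Step 9
Reactants: 15 [(2E,4E)-5-[(1R,2R)-1,2-dihydroxy-2,6,6-trimethylcyclohexyl]-3-methylpenta-2,4-dien-1-yl]triphenylphosphonium bromide; 16 (2E,4E,6E)-2,7-dimethylocta-2,4,6-trienedial
Product: 19 (2E,4E,6E,8E,10E,12E)-13-[(1R,2R)-1,2-dihydroxy-2,6,6-trimethylcyclohexyl]-2,7,11-trimethyltrideca-2,4,6,8,10,12-hexaenal, via phosphonium ylide 17 (not isolated), via 8Z aldehyde 18 (not isolated)
Conditions: 16 (3 equiv), NaOMe, MeOH/CH2Cl2, 0 °C to rt; then EtOH, 75 °C, dark
Reagents that add atoms: none
Why: Wittig olefination of the semi-stabilized allylic ylide with an excess of the symmetrical dialdehyde should form C11=C12 at one formyl group only, and the (Z) isomer 18 that accompanies the product is expected to equilibrate thermally to the all-(E) polyene.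

Step 10
Reactants: 19 (2E,4E,6E,8E,10E,12E)-13-[(1R,2R)-1,2-dihydroxy-2,6,6-trimethylcyclohexyl]-2,7,11-trimethyltrideca-2,4,6,8,10,12-hexaenal
Product: 20 (2E,4E,6E,8E,10E,12E)-13-[(1R,2R)-1,2-dihydroxy-2,6,6-trimethylcyclohexyl]-2,7,11-trimethyltrideca-2,4,6,8,10,12-hexaenoic acid
Conditions: Ag2O, NaOH, EtOH/H2O, rt, dark; then aq. NaH2PO4 to pH 5
Reagents that add atoms: Ag2O, [Ag]O[Ag]; water, O
Why: Tollens-type oxidation with Ag2O in basic medium should convert the conjugated aldehyde into the carboxylic acid without attacking the polyene or ionizing the tertiary allylic alcohol, and buffered acidification releases the acid.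

Compound list
1 | (R)-citramalic acid, (2R)-2-hydroxy-2-methylbutanedioic acid | C[C@@](O)(CC(=O)O)C(=O)O | starting material
2 | 2-[(4R)-2,2,4-trimethyl-5-oxo-1,3-dioxolan-4-yl]acetic acid | C[C@]1(CC(=O)O)OC(C)(C)OC1=O | intermediate
3 | (5R)-5-(2-hydroxyethyl)-2,2,5-trimethyl-1,3-dioxolan-4-one | C[C@]1(CCO)OC(C)(C)OC1=O | intermediate (not isolated)
4 | (3R)-3-hydroxy-3-methyloxolan-2-one | C[C@@]1(O)CCOC1=O | intermediate
5 | dilithium (3R)-3-methyl-2-(triphenylgermyl)oxolane-2,3-diolate (C2 configuration undefined) | C[C@@]1(O[Li])CCOC1(O[Li])[Ge](c1ccccc1)(c1ccccc1)c1ccccc1 | intermediate (not isolated)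
6 | (2R)-2,4-dihydroxy-2-methyl-1-(triphenylgermyl)butan-1-one | C[C@@](O)(CCO)C(=O)[Ge](c1ccccc1)(c1ccccc1)c1ccccc1 | intermediate
7 | (2R)-2-hydroxy-4-iodo-2-methyl-1-(triphenylgermyl)butan-1-one | C[C@@](O)(CCI)C(=O)[Ge](c1ccccc1)(c1ccccc1)c1ccccc1 | intermediate
8 | isobutene (2-methylpropene) | CC(C)=C | starting material
9 | (2R)-2-hydroxy-2,6,6-trimethylcyclohexan-1-one | O=C1C(C)(C)CCC[C@@]1(C)O | intermediate
10 | (2E)-3-methylpent-2-en-4-yn-1-ol | C#C/C(C)=C/CO | starting material
11 | bromo[(3E)-5-(bromomagnesiooxy)-3-methylpent-3-en-1-yn-1-yl]magnesium | Br[Mg]C#C/C(C)=C/CO[Mg]Br | intermediate (not isolated)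
12 | (1S,2R)-1-[(3E)-5-hydroxy-3-methylpent-3-en-1-yn-1-yl]-2,6,6-trimethylcyclohexane-1,2-diol | OC/C=C(C)/C#C[C@@]1(O)C(C)(C)CCC[C@@]1(C)O | intermediate
13 | (1R,2R)-1-[(1E,3E)-5-hydroxy-3-methylpenta-1,3-dien-1-yl]-2,6,6-trimethylcyclohexane-1,2-diol | OC/C=C(C)/C=C/[C@@]1(O)C(C)(C)CCC[C@@]1(C)O | intermediate
14 | (1R,2R)-1-[(1E,3E)-5-bromo-3-methylpenta-1,3-dien-1-yl]-2,6,6-trimethylcyclohexane-1,2-diol | BrC/C=C(C)/C=C/[C@@]1(O)C(C)(C)CCC[C@@]1(C)O | intermediate (not isolated)
15 | [(2E,4E)-5-[(1R,2R)-1,2-dihydroxy-2,6,6-trimethylcyclohexyl]-3-methylpenta-2,4-dien-1-yl]triphenylphosphonium bromide | [Br-].c1ccc(cc1)[P+](c1ccccc1)(c1ccccc1)C/C=C(C)/C=C/[C@@]1(O)C(C)(C)CCC[C@@]1(C)O | intermediate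
16 | (2E,4E,6E)-2,7-dimethylocta-2,4,6-trienedial | O=C/C(C)=C/C=C/C=C(C)/C=O | starting material
17 | ylide of 15, drawn as the zwitterion | c1ccc(cc1)[P+](c1ccccc1)(c1ccccc1)[CH-]/C=C(C)/C=C/[C@@]1(O)C(C)(C)CCC[C@@]1(C)O | intermediate (not isolated)
18 | (2E,4E,6E,8Z,10E,12E)-13-[(1R,2R)-1,2-dihydroxy-2,6,6-trimethylcyclohexyl]-2,7,11-trimethyltrideca-2,4,6,8,10,12-hexaenal | CC(/C=C\C=C(C)\C=C\[C@@]1(O)C(C)(C)CCC[C@@]1(C)O)=C\C=C\C=C(/C)C=O | intermediate (not isolated)
19 | (2E,4E,6E,8E,10E,12E)-13-[(1R,2R)-1,2-dihydroxy-2,6,6-trimethylcyclohexyl]-2,7,11-trimethyltrideca-2,4,6,8,10,12-hexaenal | CC(/C=C/C=C(C)/C=C/[C@@]1(O)C(C)(C)CCC[C@@]1(C)O)=C\C=C\C=C(/C)C=O | intermediate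
20 | (2E,4E,6E,8E,10E,12E)-13-[(1R,2R)-1,2-dihydroxy-2,6,6-trimethylcyclohexyl]-2,7,11-trimethyltrideca-2,4,6,8,10,12-hexaenoic acid | CC(/C=C/C=C(C)/C=C/[C@@]1(O)C(C)(C)CCC[C@@]1(C)O)=C\C=C\C=C(/C)C(=O)O | target

Total step count: 10. Longest linear sequence: 10 steps (1 to 20).

Steps most likely to fail

1. Step 5. The intermolecular addition of the nucleophilic primary radical to the unactivated alkene may be too slow, so that the chain collapses by radical–radical termination or by allylic hydrogen abstraction from isobutene. The tertiary radical may also add a second isobutene before it closes the ring. The fallback uses known chemistry, sets out from 7 and comes back at 9. Radical allylation of 7 with tributyl(2-methylallyl)stannane (AIBN, PhH, 80 °C) should give (2R)-2-hydroxy-2,6-dimethyl-1-(triphenylgermyl)hept-6-en-1-one F1. Markovnikov addition of HBr (CH2Cl2, −78 °C) should then give (2R)-6-bromo-2-hydroxy-2,6-dimethyl-1-(triphenylgermyl)heptan-1-one F2. The known 6-exo radical cyclization of a haloalkyl acylgermane ((Me3Sn)2 cat., hν, PhH), now without any alkene in the flask, closes the ring to 9.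

2. Step 6. Facial selectivity may be poor if the addition runs through the non-chelated conformer with the C5 oxygen axial, which would deliver the cis-diol, and the tetra-α-substituted ketone may react sluggishly. The fallback sets out from 9 and comes back at 13; it introduces the oxygen, not the carbon substituent, of C6 last.
   - Wittig methylenation of 9 (Ph3PCH3Br, KOtBu, toluene, 100 °C) should give (1R)-1,3,3-trimethyl-2-methylidenecyclohexan-1-ol F3.
   - Dihydroxylation with OsO4 (cat.) and NMO is expected to occur anti to the allylic C5–O bond and give (1S,2R)-1-(hydroxymethyl)-2,6,6-trimethylcyclohexane-1,2-diol F4.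
   - Oxidation of the primary alcohol (SO3·pyridine, DMSO, iPr2NEt) should give (1R,2R)-1,2-dihydroxy-2,6,6-trimethylcyclohexane-1-carbaldehyde F5.
   - Horner–Wadsworth–Emmons reaction with triethyl 3-methyl-4-phosphonocrotonate (LiCl, DBU, MeCN) should give ethyl (2E,4E)-5-[(1R,2R)-1,2-dihydroxy-2,6,6-trimethylcyclohexyl]-3-methylpenta-2,4-dienoate F6.
   - Reduction with iBu2AlH (CH2Cl2, −78 °C) returns the sequence to 13.

3. Step 3. The germyl anion may add twice after premature collapse of the lactolate, may cleave the lactone at the alkyl–oxygen bond, or may react incompletely because the neighbouring alkoxide deactivates the carbonyl group. The fallback sets out from 4 and comes back at 6. Aminolysis of 4 with MeNH(OMe)·HCl and Me3Al (CH2Cl2, 0 °C to rt) should give (2R)-2,4-dihydroxy-N-methoxy-N,2-dimethylbutanamide F7. Its chelated tetrahedral adduct with Ph3GeLi (3.3 equiv, THF, −78 °C) cannot add a second germyl group and should release 6 on work-up.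

Further compounds
F1 | step 5 | (2R)-2-hydroxy-2,6-dimethyl-1-(triphenylgermyl)hept-6-en-1-one | CC(=C)CCC[C@@](C)(O)C(=O)[Ge](c1ccccc1)(c1ccccc1)c1ccccc1
F2 | step 5 | (2R)-6-bromo-2-hydroxy-2,6-dimethyl-1-(triphenylgermyl)heptan-1-one | CC(C)(Br)CCC[C@@](C)(O)C(=O)[Ge](c1ccccc1)(c1ccccc1)c1ccccc1
F3 | step 6 | (1R)-1,3,3-trimethyl-2-methylidenecyclohexan-1-ol | C=C1C(C)(C)CCC[C@@]1(C)O
F4 | step 6 | (1S,2R)-1-(hydroxymethyl)-2,6,6-trimethylcyclohexane-1,2-diol | OC[C@@]1(O)C(C)(C)CCC[C@@]1(C)O
F5 | step 6 | (1R,2R)-1,2-dihydroxy-2,6,6-trimethylcyclohexane-1-carbaldehyde | O=C[C@@]1(O)C(C)(C)CCC[C@@]1(C)O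
F6 | step 6 | ethyl (2E,4E)-5-[(1R,2R)-1,2-dihydroxy-2,6,6-trimethylcyclohexyl]-3-methylpenta-2,4-dienoate | CCOC(=O)/C=C(C)/C=C/[C@@]1(O)C(C)(C)CCC[C@@]1(C)O
F7 | step 3 | (2R)-2,4-dihydroxy-N-methoxy-N,2-dimethylbutanamide | C[C@@](O)(CCO)C(=O)N(C)OC
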